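Ring B is closed at the isoflavanone oxidation level by making the C6–C6a bond. The step exploits two features: C6 is the methylene on O5 of ring A, so it can be carried as an ordinary aryl methyl ether, and C6a sits between ring D and C11a, so with C11a as a ketone it can be a diazo carbon. A rhodium carbenoid at C6a inserts into a C–H bond of that OMe group, turning the methyl ether into the pyran ring in one operation. The precursor is an α-diazo deoxybenzoin. Transfer hydrogenation with dynamic kinetic resolution then fixes C6a, and closure of ring C at O11–C11a, necessarily cis, gives the (6aR,11aR)-pterocarpan.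

Key step: step 13

Remark: pterocarpan numbering (O5, C6, C6a, O11, C11a; ring A prenyl-resorcinol, ring D chromene-fused) is used for the target, which the SMILES defines as (6aR,11aR). In the chromanone intermediates C2, C3 and C4 are the later C6, C6a and C11a. Compounds 1 and 11 are taken as purchasable.

Step 1
Reactants: 1 2,4-dihydroxybenzaldehyde
Product: 2 2,4-bis(methoxymethoxy)benzaldehyde
Conditions: NaH, MOMCl, DMF, 0 °C to rt
Reagents that add atoms: chloromethyl methyl ether (MOMCl), COCCl
Why: Williamson etherification protects both phenols as MOM ethers, which later direct the two ortho-lithiations.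

Step 2
Reactants: 2 2,4-bis(methoxymethoxy)benzaldehyde
Product: 4 2,4-bis(methoxymethoxy)phenol, via aryl formate 3 (not isolated)
Conditions: mCPBA, NaHCO3, CH2Cl2, 0 °C to rt; then K2CO3 (cat.), MeOH, rt
Reagents that add atoms: 3-chloroperoxybenzoic acid (mCPBA), OOC(=O)c1cccc(Cl)c1
Why: Baeyer–Villiger (Dakin-type) oxidation, in which the electron-rich aryl group migrates to oxygen, gives the aryl formate, and methanolysis frees the phenol that becomes the chromene oxygen.

Step 3
Reactants: 4 2,4-bis(methoxymethoxy)phenol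
Product: 5 2,4-bis(methoxymethoxy)-1-[(2-methylbut-3-yn-2-yl)oxy]benzene
Conditions: 3-chloro-3-methylbut-1-yne, DBU, CuCl2 (cat.), MeCN, 0 °C
Reagents that add atoms: 3-chloro-3-methylbut-1-yne, C#CC(C)(C)Cl
Why: Copper-catalysed propargylic etherification through a copper acetylide should give the hindered aryl 1,1-dimethylpropargyl ether without C-alkylation.

Step 4
Reactants: 5 2,4-bis(methoxymethoxy)-1-[(2-methylbut-3-yn-2-yl)oxy]benzene
Product: 6 6,8-bis(methoxymethoxy)-2,2-dimethyl-2H-chromene
Conditions: xylene, 140 °C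
Reagents that add atoms: none
Why: Aryl propargyl ether Claisen rearrangement, 1,5-hydrogen shift and oxa-6π electrocyclisation build the 2,2-dimethylchromene, and the single unsubstituted ortho carbon fixes the regiochemistry.

Step 5
Reactants: 6 6,8-bis(methoxymethoxy)-2,2-dimethyl-2H-chromene
Product: 8 6,8-bis(methoxymethoxy)-2,2-dimethyl-7-(3-methylbut-2-en-1-yl)-2H-chromene, via 7-lithiochromene 7 (not isolated)
Conditions: n-BuLi, THF, 0 °C; then prenyl bromide, −78 °C to rt
Reagents that add atoms: prenyl bromide (1-bromo-3-methylbut-2-ene), CC(C)=CCBr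
Why: Directed ortho-metalation should occur at C7 between the two cooperating MOM ethers, and the aryllithium is alkylated at the primary carbon of the allylic bromide.

Step 6
Reactants: 8 6,8-bis(methoxymethoxy)-2,2-dimethyl-7-(3-methylbut-2-en-1-yl)-2H-chromene
Product: 10 5-bromo-6,8-bis(methoxymethoxy)-2,2-dimethyl-7-(3-methylbut-2-en-1-yl)-2H-chromene, via 5-lithiochromene 9 (not isolated)
Conditions: n-BuLi, THF, 0 °C; then BrCl2C–CCl2Br, −78 °C
Reagents that add atoms: 1,2-dibromo-1,1,2,2-tetrachloroethane, BrC(Cl)(Cl)C(Cl)(Cl)Br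
Why: The only aromatic C–H left (C5) lies ortho to the C6 MOM ether, so a second directed ortho-metalation and quench of the aryllithium with a bromine donor should give the bromide without exposing the two alkenes to an electrophilic halogenating agent.

Step 7
Reactants: 11 1-(4-hydroxy-2-methoxyphenyl)ethan-1-one
Product: 12 1-(5-bromo-4-hydroxy-2-methoxyphenyl)ethan-1-one
Conditions: NBS, MeCN, 0 °C
Reagents that add atoms: N-bromosuccinimide (NBS), O=C1CCC(=O)N1Br
Why: Electrophilic aromatic bromination should go to C5, ortho to the hydroxyl and para to the methoxy group, because C3 between the two oxygens is shielded.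

Step 8
Reactants: 12 1-(5-bromo-4-hydroxy-2-methoxyphenyl)ethan-1-one
Product: 13 1-[5-bromo-2-methoxy-4-(methoxymethoxy)phenyl]ethan-1-one
Conditions: MOMCl, iPr2NEt, CH2Cl2, 0 °C to rt
Reagents that add atoms: chloromethyl methyl ether (MOMCl), COCCl
Why: Standard MOM protection makes the phenol inert to the strong base of the later enolate arylation.

Step 9
Reactants: 13 1-[5-bromo-2-methoxy-4-(methoxymethoxy)phenyl]ethan-1-one
Product: 14 1-[2-methoxy-4-(methoxymethoxy)-5-(3-methylbut-2-en-1-yl)phenyl]ethan-1-one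
Conditions: tributyl(3-methylbut-2-en-1-yl)stannane, Pd(PPh3)4, DMF, 100 °C
Reagents that add atoms: tributyl(3-methylbut-2-en-1-yl)stannane, CCCC[Sn](CCCC)(CCCC)CC=C(C)C
Why: Stille coupling of the aryl bromide with the prenylstannane should transfer the prenyl group through its primary carbon and give the linear prenyl arene.

Step 10
Reactants: 14 1-[2-methoxy-4-(methoxymethoxy)-5-(3-methylbut-2-en-1-yl)phenyl]ethan-1-one and 10 5-bromo-6,8-bis(methoxymethoxy)-2,2-dimethyl-7-(3-methylbut-2-en-1-yl)-2H-chromene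
Product: 15 2-[6,8-bis(methoxymethoxy)-2,2-dimethyl-7-(3-methylbut-2-en-1-yl)-2H-chromen-5-yl]-1-[2-methoxy-4-(methoxymethoxy)-5-(3-methylbut-2-en-1-yl)phenyl]ethan-1-one
Conditions: Pd2(dba)3 (cat.), XPhos, NaOtBu, toluene, 70 °C
Reagents that add atoms: none
Why: Palladium-catalysed α-arylation of the methyl ketone enolate (Buchwald–Hartwig type) joins rings A and D at the future C6a, and the doubly ortho-substituted bromide should stop the reaction after one arylation.

Step 11
Reactants: 15 tris-MOM deoxybenzoin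
Product: 16 2-[2,2-dimethyl-7-(3-methylbut-2-en-1-yl)-6,8-bis(triethylsilyloxy)-2H-chromen-5-yl]-1-[2-methoxy-5-(3-methylbut-2-en-1-yl)-4-(triethylsilyloxy)phenyl]ethan-1-one
Conditions: TESOTf, 2,2′-bipyridyl, CH2Cl2, 0 °C to rt; aqueous NaHCO3 work-up
Reagents that add atoms: triethylsilyl triflate (TESOTf), CC[Si](CC)(CC)OS(=O)(=O)C(F)(F)F
Why: Silyl triflate/2,2′-bipyridyl exchange turns aromatic MOM ethers directly into aryl silyl ethers, which removes the O–CH2 group ortho to the future carbenoid on ring D (it would undergo 1,5 C–H insertion) and leaves fluoride-labile protection.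

Step 12
Reactants: 16 tris-TES deoxybenzoin
Product: 17 2-diazo-2-[2,2-dimethyl-7-(3-methylbut-2-en-1-yl)-6,8-bis(triethylsilyloxy)-2H-chromen-5-yl]-1-[2-methoxy-5-(3-methylbut-2-en-1-yl)-4-(triethylsilyloxy)phenyl]ethan-1-one
Conditions: p-ABSA, DBU, MeCN, 0 °C
Reagents that add atoms: 4-acetamidobenzenesulfonyl azide (p-ABSA), CC(=O)Nc1ccc(cc1)S(=O)(=O)N=[N+]=[N-]
Why: Regitz diazo transfer to the methylene activated by the ketone and ring D should give the α-aryl-α-diazo ketone.

Step 13
Reactants: 17 α-diazo deoxybenzoin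
Product: 18 rac-3-[2,2-dimethyl-7-(3-methylbut-2-en-1-yl)-6,8-bis(triethylsilyloxy)-2H-chromen-5-yl]-6-(3-methylbut-2-en-1-yl)-7-(triethylsilyloxy)chroman-4-one
Conditions: Rh2(OAc)4 (2 mol%), CH2Cl2, 40 °C, slow addition of 17, high dilution
Reagents that add atoms: none
Why: Rh2(OAc)4 expels N2 from 17 to give a divalent-rhodium-bound carbenoid at C3 (the later C6a) that carries the ring A ketone and ring D, and this carbon inserts into a C–H bond of the ortho methoxy group of the benzoyl ring through a three-centre transition state in which the ether oxygen stabilises the positive charge on the methyl carbon. The closest known reaction type is the dirhodium-catalysed intramolecular C–H insertion of ortho-alkoxyaryl α-diazo ketones at the O–CH position to give chroman-4-ones, together with the known insertion of aryl diazo compounds into aryl methyl ethers. Ring B (O1–C2–C3–C4–C4a–C8a of the chromanone, that is O5–C6–C6a–C11a–C11b–C4a) closes by 1,6-insertion through a six-membered arrangement, with C2–C3 as the only new skeletal bond. The new stereocentre C3 is formed without control, on purpose, because it is α to the ketone and is set under equilibrating conditions in step 14. The step needs 1,6-insertion to win over 1,5-insertion, ylide chemistry and cyclopropanation: ring D offers no C–H bond on an atom attached to its ortho oxygen (OSiEt3), and its other ortho position is the ring-fused chromene carbon, whose double bond cannot reach the carbenoid without a four-membered ring, while the oxonium ylide from the methoxy oxygen has no easy sigmatropic exit and should revert. Slow addition at high dilution keeps the carbenoid away from the trisubstituted prenyl alkenes of other molecules.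

Step 14
Reactants: 18 racemic isoflavanone
Product: 19 (3R,4R)-3-[2,2-dimethyl-7-(3-methylbut-2-en-1-yl)-6,8-bis(triethylsilyloxy)-2H-chromen-5-yl]-6-(3-methylbut-2-en-1-yl)-7-(triethylsilyloxy)chroman-4-ol
Conditions: RuCl(p-cymene)[(R,R)-TsDPEN] (5 mol%), HCO2H/Et3N (5:2), EtOAc, 40 °C
Reagents that add atoms: none
Why: Noyori–Ikariya asymmetric transfer hydrogenation with dynamic kinetic resolution: C3 epimerises through the enol under Et3N, the (R,R) catalyst should deliver the (4R) carbinol as it does for aryl alkyl ketones, and hydride adds anti to the 3-aryl group, so the cis-(3R,4R) alcohol is expected.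

Step 15
Reactants: 19 (3R,4R)-cis-isoflavan-4-ol
Product: 21 lespecyrtin E3, via desilylated isoflavan-4-ol 20 (not isolated)
Conditions: TBAF, AcOH, THF, 0 °C; then crude 20, PPTS (cat.), CH2Cl2, rt
Reagents that add atoms: none
Why: Fluoride removes the three silyl groups, and mild acid ionises the C4 carbinol to the para-hydroxybenzyl cation of ring A, which the ortho hydroxyl of ring D traps in a 5-exo closure that can only give the cis-fused ring C, so C6a (R, untouched) dictates C11a (R).

Compound list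
1 | 2,4-dihydroxybenzaldehyde | O=Cc1ccc(O)cc1O | starting material
2 | 2,4-bis(methoxymethoxy)benzaldehyde | O=Cc1ccc(OCOC)cc1OCOC | intermediate
3 | 2,4-bis(methoxymethoxy)phenyl formate | O=COc1ccc(OCOC)cc1OCOC | intermediate
4 | 2,4-bis(methoxymethoxy)phenol | Oc1ccc(OCOC)cc1OCOC | intermediate
5 | 2,4-bis(methoxymethoxy)-1-[(2-methylbut-3-yn-2-yl)oxy]benzene | C#CC(C)(C)Oc1ccc(OCOC)cc1OCOC | intermediate
6 | 6,8-bis(methoxymethoxy)-2,2-dimethyl-2H-chromene | CC1(C)C=Cc2cc(OCOC)cc(OCOC)c2O1 | intermediate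
7 | [6,8-bis(methoxymethoxy)-2,2-dimethyl-2H-chromen-7-yl]lithium | [Li]c1c(OCOC)cc2C=CC(C)(C)Oc2c1OCOC | intermediate
8 | 6,8-bis(methoxymethoxy)-2,2-dimethyl-7-(3-methylbut-2-en-1-yl)-2H-chromene | CC(C)=CCc1c(OCOC)cc2C=CC(C)(C)Oc2c1OCOC | intermediate
9 | [6,8-bis(methoxymethoxy)-2,2-dimethyl-7-(3-methylbut-2-en-1-yl)-2H-chromen-5-yl]lithium | CC(C)=CCc1c(OCOC)c([Li])c2C=CC(C)(C)Oc2c1OCOC | intermediate
10 | 5-bromo-6,8-bis(methoxymethoxy)-2,2-dimethyl-7-(3-methylbut-2-en-1-yl)-2H-chromene | CC(C)=CCc1c(OCOC)c(Br)c2C=CC(C)(C)Oc2c1OCOC | intermediate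
11 | 1-(4-hydroxy-2-methoxyphenyl)ethan-1-one | CC(=O)c1ccc(O)cc1OC | starting material
12 | 1-(5-bromo-4-hydroxy-2-methoxyphenyl)ethan-1-one | CC(=O)c1cc(Br)c(O)cc1OC | intermediate
13 | 1-[5-bromo-2-methoxy-4-(methoxymethoxy)phenyl]ethan-1-one | CC(=O)c1cc(Br)c(OCOC)cc1OC | intermediate
14 | 1-[2-methoxy-4-(methoxymethoxy)-5-(3-methylbut-2-en-1-yl)phenyl]ethan-1-one | CC(=O)c1cc(CC=C(C)C)c(OCOC)cc1OC | intermediate
15 | 2-[6,8-bis(methoxymethoxy)-2,2-dimethyl-7-(3-methylbut-2-en-1-yl)-2H-chromen-5-yl]-1-[2-methoxy-4-(methoxymethoxy)-5-(3-methylbut-2-en-1-yl)phenyl]ethan-1-one | COc1cc(OCOC)c(CC=C(C)C)cc1C(=O)Cc1c(OCOC)c(CC=C(C)C)c(OCOC)c2OC(C)(C)C=Cc12 | intermediate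
16 | 2-[2,2-dimethyl-7-(3-methylbut-2-en-1-yl)-6,8-bis(triethylsilyloxy)-2H-chromen-5-yl]-1-[2-methoxy-5-(3-methylbut-2-en-1-yl)-4-(triethylsilyloxy)phenyl]ethan-1-one | COc1cc(O[Si](CC)(CC)CC)c(CC=C(C)C)cc1C(=O)Cc1c(O[Si](CC)(CC)CC)c(CC=C(C)C)c(O[Si](CC)(CC)CC)c2OC(C)(C)C=Cc12 | intermediate
17 | 2-diazo-2-[2,2-dimethyl-7-(3-methylbut-2-en-1-yl)-6,8-bis(triethylsilyloxy)-2H-chromen-5-yl]-1-[2-methoxy-5-(3-methylbut-2-en-1-yl)-4-(triethylsilyloxy)phenyl]ethan-1-one | COc1cc(O[Si](CC)(CC)CC)c(CC=C(C)C)cc1C(=O)C(=[N+]=[N-])c1c(O[Si](CC)(CC)CC)c(CC=C(C)C)c(O[Si](CC)(CC)CC)c2OC(C)(C)C=Cc12 | intermediate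
18 | rac-3-[2,2-dimethyl-7-(3-methylbut-2-en-1-yl)-6,8-bis(triethylsilyloxy)-2H-chromen-5-yl]-6-(3-methylbut-2-en-1-yl)-7-(triethylsilyloxy)chroman-4-one | O=C1c2cc(CC=C(C)C)c(O[Si](CC)(CC)CC)cc2OCC1c1c(O[Si](CC)(CC)CC)c(CC=C(C)C)c(O[Si](CC)(CC)CC)c2OC(C)(C)C=Cc12 | intermediate
19 | (3R,4R)-3-[2,2-dimethyl-7-(3-methylbut-2-en-1-yl)-6,8-bis(triethylsilyloxy)-2H-chromen-5-yl]-6-(3-methylbut-2-en-1-yl)-7-(triethylsilyloxy)chroman-4-ol | CC(C)=CCc1cc2c(cc1O[Si](CC)(CC)CC)OC[C@@H](c1c(O[Si](CC)(CC)CC)c(CC=C(C)C)c(O[Si](CC)(CC)CC)c3OC(C)(C)C=Cc13)[C@H]2O | intermediate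
20 | (3R,4R)-3-[6,8-dihydroxy-2,2-dimethyl-7-(3-methylbut-2-en-1-yl)-2H-chromen-5-yl]-6-(3-methylbut-2-en-1-yl)chromane-4,7-diol | CC(C)=CCc1cc2c(cc1O)OC[C@@H](c1c(O)c(CC=C(C)C)c(O)c3OC(C)(C)C=Cc13)[C@H]2O | intermediate
21 | lespecyrtin E3, the (6aR,11aR)-pterocarpan | CC(C)=CCc1cc2c(cc1O)OC[C@H]1c3c4c(c(O)c(CC=C(C)C)c3O[C@@H]21)OC(C)(C)C=C4 | target

Total step count: 15. Longest linear sequence: 12 steps (steps 1–6 and 10–15 from compound 1).

Steps most likely to fail

Step 13. The carbenoid may be diverted before it reaches the methyl C–H bonds: the ether oxygen may attack to give an oxonium ylide that undergoes methyl shift, the ketone may undergo Wolff rearrangement, or carbenoid formation at the crowded diazo carbon may be too slow. The fallback sets out from 15 and comes back at 18. MgI2 etherate (toluene/Et2O, 60 °C) should remove, by chelation, only the methyl ether ortho to the ketone and give the 2-hydroxydeoxybenzoin F1. Paraformaldehyde and Et2NH in MeOH at reflux then give, by α-methylenation and oxa-Michael closure, the tris-MOM isoflavanone F2; here ring B closes at O5–C6 instead. Treatment of F2 with TESOTf and 2,2′-bipyridyl as in step 11 gives 18.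

Step 10. Oxidative addition and reductive elimination at the doubly ortho-substituted, electron-rich bromide may be slow, so that protodebromination and self-condensation of the ketone take over. The fallback sets out from 14 and 8 and comes back at 15. 14 with LiN(SiMe3)2 and CF3CO2CH2CF3 (THF, −78 °C) gives the trifluoroacetyl ketone F3, which with MsN3 and Et3N in MeCN gives the diazo ketone F4. 8 is lithiated as in step 6 (aryllithium 9) and quenched with B(OMe)3 and then dilute acid to give the boronic acid F5. F4 and F5 (as its boroxine) with iPr2NH in 1,2-dichloroethane at 80 °C should couple without a metal catalyst: the diazo carbon attacks boron, the aryl group shifts from boron to carbon with loss of N2, and protodeboronation gives 15.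

Step 12. Deprotonation of the hindered methylene by DBU may be incomplete, and the amidine base may strip aryl silyl groups during a long reaction. The fallback sets out from 16 and comes back at 17. LiN(SiMe3)2 (THF, −78 °C) and CF3CO2CH2CF3 give the trifluoroacetyl ketone F6, and MsN3 with Et3N in dry MeCN then transfers the diazo group with loss of the trifluoroacetyl group (deacylative diazo transfer) to give 17.

Further compounds
F1 | step 13 | 2-[6,8-bis(methoxymethoxy)-2,2-dimethyl-7-(3-methylbut-2-en-1-yl)-2H-chromen-5-yl]-1-[2-hydroxy-4-(methoxymethoxy)-5-(3-methylbut-2-en-1-yl)phenyl]ethan-1-one | COCOc1cc(O)c(cc1CC=C(C)C)C(=O)Cc1c(OCOC)c(CC=C(C)C)c(OCOC)c2OC(C)(C)C=Cc12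
F2 | step 13 | rac-3-[6,8-bis(methoxymethoxy)-2,2-dimethyl-7-(3-methylbut-2-en-1-yl)-2H-chromen-5-yl]-7-(methoxymethoxy)-6-(3-methylbut-2-en-1-yl)chroman-4-one | O=C1c2cc(CC=C(C)C)c(OCOC)cc2OCC1c1c(OCOC)c(CC=C(C)C)c(OCOC)c2OC(C)(C)C=Cc12
F3 | step 10 | 4,4,4-trifluoro-1-[2-methoxy-4-(methoxymethoxy)-5-(3-methylbut-2-en-1-yl)phenyl]butane-1,3-dione | COc1cc(OCOC)c(CC=C(C)C)cc1C(=O)CC(=O)C(F)(F)F
F4 | step 10 | 2-diazo-1-[2-methoxy-4-(methoxymethoxy)-5-(3-methylbut-2-en-1-yl)phenyl]ethan-1-one | COc1cc(OCOC)c(CC=C(C)C)cc1C(=O)C=[N+]=[N-]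
F5 | step 10 | [6,8-bis(methoxymethoxy)-2,2-dimethyl-7-(3-methylbut-2-en-1-yl)-2H-chromen-5-yl]boronic acid | CC(C)=CCc1c(OCOC)c(B(O)O)c2C=CC(C)(C)Oc2c1OCOC
F6 | step 12 | 2-[2,2-dimethyl-7-(3-methylbut-2-en-1-yl)-6,8-bis(triethylsilyloxy)-2H-chromen-5-yl]-4,4,4-trifluoro-1-[2-methoxy-5-(3-methylbut-2-en-1-yl)-4-(triethylsilyloxy)phenyl]butane-1,3-dione | COc1cc(O[Si](CC)(CC)CC)c(CC=C(C)C)cc1C(=O)C(C(=O)C(F)(F)F)c1c(O[Si](CC)(CC)CC)c(CC=C(C)C)c(O[Si](CC)(CC)CC)c2OC(C)(C)C=Cc12
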